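**Plan**
- Retrosynthesis: the C-6 O-acyl bond and the C-11–C-12 bond (ester carbon from CO on a C-7 ethynyl group) are cut first. Ring B is then cut at C6–C7 and C8–C9 in one operation, leaving a ring A iodo aldehyde and the vinyl group of a silyl enyne.
- Enabling feature: in ring B the carbinol carbon C-6 (on C-5) and the methylene C-9 (on quaternary C-10) are 1,4-related across the ring fusion, and C-7 bears an sp2 carbon. A C-9 radical and a C-6 aldehyde can therefore be bridged by the alkene of a conjugated enyne whose propargylic carbon becomes C-7.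
- Forward: ring A from (R)-carvone (steps 1–8); ring B by a CrCl2-mediated radical–polar crossover annulation (step 9); then alkyne unmasking, esterification, hydromethoxycarbonylation and desilylation.
- Stereochemistry: C-3 from carvone (Criegee, retention); C-1 by cis-selective Luche reduction; C-10 by cyclopropanation anti to the C-1 silyloxy group; C-5 by kinetic protonation anti to the C-10 methyl; C-6 and C-7 in the chair-like ring closure of step 9.

Key step: step 9

Remark: positions follow eudesmane numbering (ring A = C-1 to C-5 and C-10; ring B = C-5 to C-10; C-14 angular methyl, C-15 exocyclic methylene; β = face of C-14). Centres that become sp2 in a later step (C-4 and C-5 in 11–13), the enol ether geometry of 15 and the allene axis of 18 are left unspecified. TBS = tert-butyldimethylsilyl, TMS = trimethylsilyl.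

**Route**

Step 1
Reactants: 1 (R)-(−)-carvone
Product: 4 (R)-5-acetoxy-2-methylcyclohex-2-en-1-one, via methoxy hydroperoxide 2 (not isolated), via peracetate 3 (not isolated)
Conditions: O3, CH2Cl2/MeOH, −78 °C; then Ac2O, Et3N, DMAP (cat.), 0 to 40 °C
Reagents that add atoms: ozone [O-][O+]=O; methanol CO
Why: Chemoselective ozonolysis of the electron-rich isopropenyl group in methanol and Criegee rearrangement of the derived peracetate should replace the side chain by acetoxy with retention, so the carvone stereocentre becomes the C-3 carbinol centre.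

Step 2
Reactants: 4 (R)-5-acetoxy-2-methylcyclohex-2-en-1-one
Product: 6 (1R,5R)-2-methylcyclohex-2-ene-1,5-diol (cis), via hydroxy acetate 5 (not isolated)
Conditions: NaBH4, CeCl3·7H2O, MeOH, −78 °C; then K2CO3, MeOH, 25 °C
Reagents that add atoms: none
Why: Luche reduction should deliver hydride 1,2 and axially to give the pseudo-equatorial alcohol cis to the acetoxy group (C-1 and C-3 oxygens cis), and carbonate methanolysis then removes the acetate once the elimination-prone β-acetoxy ketone is gone.

Step 3
Reactants: 6 (1R,5R)-2-methylcyclohex-2-ene-1,5-diol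
Product: 7 bis-TBS ether of 6
Conditions: TBSCl, imidazole, DMF, 25 °C
Reagents that add atoms: tert-butyldimethylsilyl chloride CC(C)(C)[Si](C)(C)Cl
Why: Standard imidazole-promoted silylation protects both secondary alcohols without touching the stereocentres.

Step 4
Reactants: 7 bis-TBS ether of 6
Product: 8 (4R,6S)-4,6-bis(TBS-oxy)-3-methylcyclohex-2-en-1-one
Conditions: CrO3, 3,5-dimethylpyrazole, CH2Cl2, −20 °C
Reagents that add atoms: chromium trioxide O=[Cr](=O)=O
Why: Allylic oxidation with the CrO3/3,5-dimethylpyrazole complex should turn the only allylic ring CH2 into the enone carbonyl (C-4) without moving the double bond, because transposition would place oxygen on a fully substituted carbon.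

Step 5
Reactants: 8 (4R,6S)-4,6-bis(TBS-oxy)-3-methylcyclohex-2-en-1-one
Product: 9 3,5-bis(TBS-oxy)-6-methylbicyclo[4.1.0]heptan-2-one (cyclopropane CH2 anti to both silyloxy groups)
Conditions: Me3S(O)I, NaH, DMSO, 25 to 50 °C
Reagents that add atoms: trimethylsulfoxonium iodide C[S+](C)(C)=O.[I-]
Why: Corey–Chaykovsky cyclopropanation (conjugate addition of the sulfoxonium ylide anti to the adjacent silyloxy group, then 3-exo-tet closure) should create the quaternary C-10 with the new CH2 (C-9) on the face opposite both silyloxy groups.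

Step 6
Reactants: 9 cyclopropyl ketone
Product: 11 4,6-bis(TBS-oxy)-2-(dimethoxymethyl)-3-(iodomethyl)-3-methylcyclohexan-1-one, via silyl enol ether 10 (not isolated)
Conditions: TMSI, CH2Cl2, −78 to −20 °C; then HC(OMe)3, TMSOTf (cat.), −78 °C
Reagents that add atoms: iodotrimethylsilane C[Si](C)(C)I; trimethyl orthoformate COC(OC)OC
Why: Iodide should open the silyl-activated cyclopropyl ketone by homo-conjugate addition at the cyclopropane CH2, cleaving the external bond that overlaps with the carbonyl π system, and the silyl enol ether is then formylated by Mukaiyama-type addition to the orthoformate-derived oxocarbenium ion; C-10 keeps its configuration.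

Step 7
Reactants: 11 keto acetal
Product: 14 3,5-bis(TBS-oxy)-6-(iodomethyl)-2,6-dimethylcyclohex-1-ene-1-carbaldehyde, via tertiary alcohol 12 (not isolated), via hydroxy aldehyde 13 (not isolated)
Conditions: MeLi, CeCl3, THF, −78 °C; cold quench, then p-TsOH (cat.), acetone/H2O, 25 to 40 °C
Reagents that add atoms: methyllithium [Li]C
Why: The non-basic organocerium reagent should add 1,2 to the hindered, enolisable ketone without triggering alkylation by the iodide, and acid then hydrolyses the acetal and dehydrates the β-hydroxy aldehyde to the conjugated tetrasubstituted enal.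

Step 8
Reactants: 14 conjugated enal
Product: 16 1β,3β-bis(TBS-oxy)-10α-(iodomethyl)-10β-methyl-4-methylenecyclohexane-5β-carbaldehyde (5α-H), via silyl dienol ether 15 (not isolated)
Conditions: TMSOTf, Et3N, CH2Cl2, −78 to 0 °C; then TBAF premixed with excess AcOH, THF, −78 °C
Reagents that add atoms: none
Why: γ-Deprotonation of the O-silylated enal at the methyl group cis to the formyl group gives the silyl dienol ether, and fluoride release of the dienolate in the presence of excess acetic acid should give kinetic α-protonation (deconjugative protonation) faster than alkylation by the iodide, setting C-5 by proton delivery anti to the pseudo-axial C-10 methyl while creating the exocyclic methylene.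

Step 9
Reactants: 16 ring A iodo aldehyde; 17 but-3-en-1-yn-1-yl(trimethyl)silane
Product: 20 1β,3β-bis(TBS-oxy)-13-(trimethylsilyl)-12-noreudesm-4(15)-en-11(13)-yn-6α-ol, via allenylchromium dichloride 18 (not isolated), via chromium alkoxide 19 (not isolated)
Conditions: CrCl2 (6 equiv), CoPc (cobalt phthalocyanine, C32H16N8Co, 5 mol %), 17 (5 equiv), DMF, 25 to 40 °C; aq. NH4Cl work-up
Reagents that add atoms: none
Why: Proposed new method: CrCl2, relayed by CoPc, abstracts iodine from the neopentyl-type iodide of 16 to give the C-9 radical, which adds to the CH2 terminus of enyne 17 (C8–C9 bond), and the resulting propargyl radical is reduced by a second CrCl2 to the allenyl/propargyl trivalent chromium species 18, which adds through its γ-carbon to the tethered aldehyde (C6–C7 bond) to give alkoxide 19. The closest known reaction type is the CrCl2-mediated three-component coupling of alkyl iodides with 1,3-dienes or 1,3-enynes and aldehydes by sequential radical addition and organochromium carbonyl addition, made annulative here because iodide and aldehyde sit on the adjacent ring A carbons C-10 and C-5. Ring B is closed in the polar event as a 6-exo-trig carbonyl addition (intramolecular Nozaki–Hiyama–Kishi-type propargylation), whereas the radical step is intermolecular. C-6 and C-7 are set in a chair-like chromium-bridged transition state fused to the ring A chair, in which the aldehyde oxygen lies equatorial (6α) to avoid the syn-axial C-10 methyl and the alkynyl group lies equatorial (7β), while the fixed trans CHO/CH2 relationship at C-5/C-10 gives the trans ring fusion. The step needs (i) radical addition to 17 to outrun direct capture of the hindered primary radical by chromium, secured by excess enyne, since cyclisation of the C-9 radical onto the C-6 aldehyde or the C-4 methylene would be a four-membered or 5-endo closure, (ii) bond formation at the propargylic carbon and not at the silylated alkyne carbon, secured because the latter would require an eight-membered cyclic allene, (iii) no enolisation of the β,γ-unsaturated aldehyde, secured by the neutral medium, and (iv) reduction of the stabilised propargyl radical by the excess CrCl2 to outrun its slow 6-exo or 7-endo addition to the C-4 methylene.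

Step 10
Reactants: 20 silyl alkyne
Product: 21 1β,3β-bis(TBS-oxy)-12-noreudesm-4(15)-en-11(13)-yn-6α-ol
Conditions: K2CO3, MeOH, 25 °C
Reagents that add atoms: none
Why: Carbonate methanolysis should cleave only the alkynyl C–Si bond (protodesilylation of a silyl alkyne) and leave the silyl ethers intact.

Step 11
Reactants: 22 methyl 2-(hydroxymethyl)acrylate
Product: 23 methyl 2-[(TBS-oxy)methyl]acrylate
Conditions: TBSCl, imidazole, CH2Cl2, 0 to 25 °C
Reagents that add atoms: tert-butyldimethylsilyl chloride CC(C)(C)[Si](C)(C)Cl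
Why: Standard silylation of the primary allylic alcohol.

Step 12
Reactants: 23 methyl 2-[(TBS-oxy)methyl]acrylate
Product: 24 2-[(TBS-oxy)methyl]acrylic acid
Conditions: LiOH, THF/H2O, 0 °C; then 1 M HCl to pH 3
Reagents that add atoms: lithium hydroxide [Li+].[OH-]
Why: Mild saponification (acyl–oxygen cleavage) should free the acid without loss of the silyl ether or conjugate addition.

Step 13
Reactants: 21 terminal alkyne alcohol; 24 2-[(TBS-oxy)methyl]acrylic acid
Product: 26 6α-O-{2-[(TBS-oxy)methyl]acryloyl} ester of 21, via mixed anhydride 25 (not isolated)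
Conditions: 24, 2,4,6-trichlorobenzoyl chloride, Et3N, THF, 25 °C; then 21, DMAP, toluene, 25 to 40 °C
Reagents that add atoms: none
Why: Yamaguchi esterification (mixed anhydride, DMAP acyl transfer) should acylate the hindered equatorial C-6 alcohol with retention, before any C-12 carbonyl exists that could lactonise onto it.

Step 14
Reactants: 26 alkyne ester
Product: 27 methyl 1β,3β-bis(TBS-oxy)-6α-({2-[(TBS-oxy)methyl]acryloyl}oxy)eudesma-4(15),11(13)-dien-12-oate
Conditions: Pd(OAc)2 (2 mol %), 2-pyridyldiphenylphosphine (40 mol %), MeSO3H (20 mol %), CO (20 bar), MeOH (10 equiv), CH2Cl2, 45 °C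
Reagents that add atoms: carbon monoxide [C-]#[O+]; methanol CO
Why: Markovnikov hydromethoxycarbonylation of the terminal alkyne (hydropalladation with Pd on the internal carbon, CO insertion, methanolysis) should give the 2-substituted acrylate directly, the alkyne reacting far faster than the 1,1-disubstituted alkenes, while the excess of pyridylphosphine over acid and the low methanol concentration keep the silyl ethers intact.

Step 15
Reactants: 27 tris-silyl ether
Product: 28 methyl 1β,3β-dihydroxy-6α-{[2-(hydroxymethyl)acryloyl]oxy}eudesma-4(15),11(13)-dien-12-oate (CNP0247525.1)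
Conditions: HF·pyridine, THF/pyridine, 0 to 25 °C
Reagents that add atoms: none
Why: Fluoride-mediated desilylation should free the three hydroxyl groups without touching the esters or alkenes.

**Compound list**

1 | (R)-(−)-carvone | CC(=C)[C@@H]1CC=C(C)C(=O)C1 | starting material
2 | (5R)-5-(1-hydroperoxy-1-methoxyethyl)-2-methylcyclohex-2-en-1-one | COC(C)(OO)[C@@H]1CC=C(C)C(=O)C1 | intermediate
3 | (5R)-5-(1-acetylperoxy-1-methoxyethyl)-2-methylcyclohex-2-en-1-one | COC(C)(OOC(C)=O)[C@@H]1CC=C(C)C(=O)C1 | intermediate
4 | (R)-5-acetoxy-2-methylcyclohex-2-en-1-one | CC(=O)O[C@@H]1CC=C(C)C(=O)C1 | intermediate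
5 | (1R,5R)-5-acetoxy-2-methylcyclohex-2-en-1-ol (cis) | CC1=CC[C@@H](OC(C)=O)C[C@H]1O | intermediate
6 | (1R,5R)-2-methylcyclohex-2-ene-1,5-diol (cis) | CC1=CC[C@@H](O)C[C@H]1O | intermediate
7 | bis-TBS ether of 6 | CC1=CC[C@@H](O[Si](C)(C)C(C)(C)C)C[C@H]1O[Si](C)(C)C(C)(C)C | intermediate
8 | (4R,6S)-4,6-bis(TBS-oxy)-3-methylcyclohex-2-en-1-one | CC1=CC(=O)[C@@H](O[Si](C)(C)C(C)(C)C)C[C@H]1O[Si](C)(C)C(C)(C)C | intermediate
9 | 3,5-bis(TBS-oxy)-6-methylbicyclo[4.1.0]heptan-2-one, CH2 bridge anti to both silyloxy groups | C[C@@]12C[C@@H]1C(=O)[C@@H](O[Si](C)(C)C(C)(C)C)C[C@H]2O[Si](C)(C)C(C)(C)C | intermediate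
10 | TMS enol ether of the 3-(iodomethyl)-3-methyl ketone (iodomethyl trans to the C-1 silyloxy group) | C1=C(O[Si](C)(C)C)[C@@H](O[Si](C)(C)C(C)(C)C)C[C@@H](O[Si](C)(C)C(C)(C)C)[C@]1(C)CI | intermediate
11 | 4,6-bis(TBS-oxy)-2-(dimethoxymethyl)-3-(iodomethyl)-3-methylcyclohexan-1-one (C-2 epimers) | COC(OC)C1C(=O)[C@@H](O[Si](C)(C)C(C)(C)C)C[C@@H](O[Si](C)(C)C(C)(C)C)[C@]1(C)CI | intermediate
12 | tertiary methyl carbinol from 11 | COC(OC)C1C(C)(O)[C@@H](O[Si](C)(C)C(C)(C)C)C[C@@H](O[Si](C)(C)C(C)(C)C)[C@]1(C)CI | intermediate
13 | β-hydroxy aldehyde from 12 | O=CC1C(C)(O)[C@@H](O[Si](C)(C)C(C)(C)C)C[C@@H](O[Si](C)(C)C(C)(C)C)[C@]1(C)CI | intermediate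
14 | 3,5-bis(TBS-oxy)-6-(iodomethyl)-2,6-dimethylcyclohex-1-ene-1-carbaldehyde | O=CC1=C(C)[C@@H](O[Si](C)(C)C(C)(C)C)C[C@@H](O[Si](C)(C)C(C)(C)C)[C@]1(C)CI | intermediate
15 | TMS dienol ether of 14 (exocyclic methylene) | C[Si](C)(C)OC=C1C(=C)[C@@H](O[Si](C)(C)C(C)(C)C)C[C@@H](O[Si](C)(C)C(C)(C)C)[C@]1(C)CI | intermediate
16 | ring A iodo aldehyde: 1β,3β-bis(TBS-oxy), 4-methylene, 5α-H/5β-CHO, 10β-methyl, 10α-CH2I | O=C[C@H]1C(=C)[C@@H](O[Si](C)(C)C(C)(C)C)C[C@@H](O[Si](C)(C)C(C)(C)C)[C@]1(C)CI | intermediate
17 | but-3-en-1-yn-1-yl(trimethyl)silane | C=CC#C[Si](C)(C)C | starting material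
18 | allenylchromium dichloride from 16 and 17 | O=C[C@H]1C(=C)[C@@H](O[Si](C)(C)C(C)(C)C)C[C@@H](O[Si](C)(C)C(C)(C)C)[C@]1(C)CCC=C=C([Si](C)(C)C)[Cr](Cl)Cl | intermediate
19 | chromium dichloride alkoxide of 20 | Cl[Cr](Cl)O[C@@H]1[C@H]2C(=C)[C@@H](O[Si](C)(C)C(C)(C)C)C[C@@H](O[Si](C)(C)C(C)(C)C)[C@]2(C)CC[C@H]1C#C[Si](C)(C)C | intermediate
20 | 1β,3β-bis(TBS-oxy)-13-(trimethylsilyl)-12-noreudesm-4(15)-en-11(13)-yn-6α-ol (5α-H, 7α-H) | O[C@@H]1[C@H]2C(=C)[C@@H](O[Si](C)(C)C(C)(C)C)C[C@@H](O[Si](C)(C)C(C)(C)C)[C@]2(C)CC[C@H]1C#C[Si](C)(C)C | intermediate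
21 | 1β,3β-bis(TBS-oxy)-12-noreudesm-4(15)-en-11(13)-yn-6α-ol | O[C@@H]1[C@H]2C(=C)[C@@H](O[Si](C)(C)C(C)(C)C)C[C@@H](O[Si](C)(C)C(C)(C)C)[C@]2(C)CC[C@H]1C#C | intermediate
22 | methyl 2-(hydroxymethyl)acrylate | C=C(CO)C(=O)OC | starting material
23 | methyl 2-[(TBS-oxy)methyl]acrylate | C=C(CO[Si](C)(C)C(C)(C)C)C(=O)OC | intermediate
24 | 2-[(TBS-oxy)methyl]acrylic acid | C=C(CO[Si](C)(C)C(C)(C)C)C(=O)O | intermediate
25 | mixed anhydride of 24 with 2,4,6-trichlorobenzoic acid | C=C(CO[Si](C)(C)C(C)(C)C)C(=O)OC(=O)c1c(Cl)cc(Cl)cc1Cl | intermediate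
26 | 6α-O-{2-[(TBS-oxy)methyl]acryloyl} ester of 21 | C=C(CO[Si](C)(C)C(C)(C)C)C(=O)O[C@@H]1[C@H]2C(=C)[C@@H](O[Si](C)(C)C(C)(C)C)C[C@@H](O[Si](C)(C)C(C)(C)C)[C@]2(C)CC[C@H]1C#C | intermediate
27 | methyl 1β,3β-bis(TBS-oxy)-6α-({2-[(TBS-oxy)methyl]acryloyl}oxy)eudesma-4(15),11(13)-dien-12-oate | C=C(CO[Si](C)(C)C(C)(C)C)C(=O)O[C@@H]1[C@H]2C(=C)[C@@H](O[Si](C)(C)C(C)(C)C)C[C@@H](O[Si](C)(C)C(C)(C)C)[C@]2(C)CC[C@H]1C(=C)C(=O)OC | intermediate
28 | methyl 1β,3β-dihydroxy-6α-{[2-(hydroxymethyl)acryloyl]oxy}eudesma-4(15),11(13)-dien-12-oate (1R,3S,5S,6S,7S,10R) | C=C(CO)C(=O)O[C@@H]1[C@H]2C(=C)[C@@H](O)C[C@@H](O)[C@]2(C)CC[C@H]1C(=C)C(=O)OC | target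

**Totals and risks**

Total step count: 15. Longest linear sequence: 13 steps, namely steps 1 to 10 and 13 to 15; steps 11 and 12 prepare the acid 24.

The three steps most likely to fail, in order of risk, each with its fallback:

Risk at step 9, the key step: the C-9 radical may be captured by chromium or reduced before it adds to the enyne, so that the iodide is lost to simple reduction or to intermolecular carbonyl addition. Fallback for step 9: the two bonds are made in separate, known operations. Setting out from 16, a Giese addition of the iodide-derived radical to acrolein, run with tris-trimethylsilylsilane and AIBN in toluene at 80 °C, should give the ring A dialdehyde F1. A proline-catalysed intramolecular aldol addition, in which the enamine of the unbranched aldehyde adds to the hindered α-branched one, should then close ring B to the trans-fused β-hydroxy aldehyde F2. Seyferth–Gilbert homologation with the Ohira–Bestmann reagent, K2CO3 and MeOH converts the formyl group into the terminal alkyne and returns to the route at 21.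

Risk at step 8: the deconjugated aldehyde may revert to the conjugated enal, by γ-protonation of the dienolate or by enolisation during isolation. Fallback for step 8: the labile aldehyde is trapped by reduction as it forms. Setting out from 14, acetylation under enolising conditions with Ac2O, Et3N and DMAP at 60 °C should give the dienol acetate F3. NaBH4 in ethanol at 0 °C cleaves the enol ester, the dienolate is protonated at the α-carbon by the solvent, and the β,γ-unsaturated aldehyde is reduced at once to the homoallylic alcohol F4. Buffered Dess–Martin oxidation just before the key step returns to the route at 16.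

Risk at step 6: iodide attack at the hindered cyclopropane CH2 may be slow, with competing loss of the silyl ethers to iodotrimethylsilane. Fallback for step 6: C-9 is introduced as a masked hydroxymethyl nucleophile. Setting out from 8, conjugate addition of the Grignard reagent i-PrOMe2SiCH2MgCl with catalytic CuBr·SMe2 and TMSCl, anti to the C-1 silyloxy group, should give the silyl enol ether F5. Orthoformate and TMSOTf as in step 6 give the keto acetal F6. Tamao oxidation with KF, KHCO3 and H2O2 gives the primary alcohol F7, and Appel iodination with PPh3, I2 and imidazole returns to the route at 11.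

Further compounds

F1 | step 9 | ring A dialdehyde (Giese adduct of 16 with acrolein) | O=C[C@H]1C(=C)[C@@H](O[Si](C)(C)C(C)(C)C)C[C@@H](O[Si](C)(C)C(C)(C)C)[C@]1(C)CCCC=O
F2 | step 9 | 6α-hydroxy-7β-formyl trans-decalin (aldol product) | O[C@@H]1[C@H]2C(=C)[C@@H](O[Si](C)(C)C(C)(C)C)C[C@@H](O[Si](C)(C)C(C)(C)C)[C@]2(C)CC[C@H]1C=O
F3 | step 8 | dienol acetate of 14 | CC(=O)OC=C1C(=C)[C@@H](O[Si](C)(C)C(C)(C)C)C[C@@H](O[Si](C)(C)C(C)(C)C)[C@]1(C)CI
F4 | step 8 | homoallylic alcohol corresponding to 16 | OC[C@H]1C(=C)[C@@H](O[Si](C)(C)C(C)(C)C)C[C@@H](O[Si](C)(C)C(C)(C)C)[C@]1(C)CI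
F5 | step 6 | TMS enol ether with 3-[(isopropoxydimethylsilyl)methyl] group | C1=C(O[Si](C)(C)C)[C@@H](O[Si](C)(C)C(C)(C)C)C[C@@H](O[Si](C)(C)C(C)(C)C)[C@]1(C)C[Si](C)(C)OC(C)C
F6 | step 6 | keto acetal with 3-[(isopropoxydimethylsilyl)methyl] group | COC(OC)C1C(=O)[C@@H](O[Si](C)(C)C(C)(C)C)C[C@@H](O[Si](C)(C)C(C)(C)C)[C@]1(C)C[Si](C)(C)OC(C)C
F7 | step 6 | keto acetal with 3-(hydroxymethyl) group | COC(OC)C1C(=O)[C@@H](O[Si](C)(C)C(C)(C)C)C[C@@H](O[Si](C)(C)C(C)(C)C)[C@]1(C)CO
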